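**Assumption:** glicoricone has no stereocentre and its prenyl alkene carries two identical methyl groups, so there is no configuration to set; the route delivers the single achiral compound.

## Retrosynthetic overview
1. Glicoricone (14) ⇐ fluoride removal of two aryl TIPS ethers from 13.
2. 13 ⇐ one radical arylation–annulation: the aryl radical from iodide 8 adds to the α-carbon of o-hydroxyaryl enaminone 12, forming C3–C1′, and the pyranone then closes (O1–C2).
3. 8 ⇐ symmetric 1-methoxy-3,5-bis(TIPSO)benzene 5 by two successive OMe-directed ortho-lithiations (prenyl first, then iodine). Bulky OTIPS groups keep the position between them untouched.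
4. 5 ⇐ resorcinol by silylation, sterically controlled Ir C–H borylation/oxidation at C5, and O-methylation. 12 ⇐ resorcinol + acetic acid + DMF-DMA.
5. Ring order: both benzene rings come from resorcinol; the pyranone ring (ring C) is formed last, in the key step.

Numbering convention: numbers are given to every compound whose atoms end up in the target and to all intermediates. Auxiliary reagents (TIPSCl, B2pin2, Oxone, I2) are given with SMILES in the step where they are used.

## Route

**Step 1**
Reactants: 1, resorcinol
Product: 2, 1,3-bis(triisopropylsilyloxy)benzene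
Conditions: TIPSCl (2.2 equiv), imidazole, DMF, rt → 50 °C
Reagents that add atoms: triisopropylsilyl chloride, CC(C)[Si](Cl)(C(C)C)C(C)C
Why: Standard phenol silylation; the bulky TIPS ethers are chosen because they later block the ring position between them and do not direct lithiation.

**Step 2**
Reactants: 2
Product: 3, 3,5-bis(triisopropylsilyloxy)phenol
Conditions: [Ir(OMe)(cod)]2 (1.5 mol %), dtbpy (3 mol %), B2pin2, hexane, 80 °C; then Oxone, acetone/H2O, rt (one pot)
Reagents that add atoms: Oxone (KHSO5), [K+].OOS(=O)(=O)[O-] (source of the new O); B2pin2, CC1(C)OB(OC1(C)C)B1OC(C)(C)C(C)(C)O1 (boron is only transient)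
Why: Ir-catalysed C–H borylation is sterically controlled, and C5–H is the only C–H without an ortho substituent; oxidation of the aryl boronate then gives the phenol with the 1,3,5-trioxygenation pattern.

**Step 3**
Reactants: 3; 4, iodomethane
Product: 5, 1-methoxy-3,5-bis(triisopropylsilyloxy)benzene
Conditions: MeI, K2CO3, acetone, 40 °C
Reagents that add atoms: iodomethane, CI
Why: Williamson O-methylation of the only free phenol; the hindered aryl TIPS ethers tolerate carbonate in acetone.

**Step 4**
Reactants: 5; 6, prenyl bromide (1-bromo-3-methylbut-2-ene)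
Product: 7, 1-methoxy-2-(3-methylbut-2-en-1-yl)-3,5-bis(triisopropylsilyloxy)benzene
Conditions: n-BuLi, TMEDA, THF, 0 °C; CuBr·SMe2, −40 °C; prenyl bromide, → rt
Reagents that add atoms: prenyl bromide, CC(C)=CCBr
Why: Directed ortho-metalation by OMe (the two ortho sites are equivalent by symmetry, and the site between the two non-coordinating OTIPS groups is not lithiated), followed by copper-mediated SN2 allylation to give the linear prenyl group.

**Step 5**
Reactants: 7
Product: 8, 1-iodo-2-methoxy-3-(3-methylbut-2-en-1-yl)-4,6-bis(triisopropylsilyloxy)benzene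
Conditions: s-BuLi, TMEDA, THF, −78 → −40 °C; I2, −78 °C
Reagents that add atoms: iodine, II
Why: Second directed ortho-metalation at the only remaining C–H ortho to OMe, run cold so that the benzylic/allylic prenyl CH2 is not deprotonated; iodine quench fixes the halide between OMe and OTIPS.

**Step 6**
Reactants: 1, resorcinol; 9, acetic acid
Product: 10, 1-(2,4-dihydroxyphenyl)ethan-1-one
Conditions: AcOH, BF3·OEt2, 90 °C
Reagents that add atoms: acetic acid, CC(=O)O
Why: Nencki-type Friedel–Crafts C-acylation of resorcinol, which goes at C4 (ortho to one OH, para to the other).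

**Step 7**
Reactants: 10; 11, N,N-dimethylformamide dimethyl acetal
Product: 12, (E)-1-(2,4-dihydroxyphenyl)-3-(dimethylamino)prop-2-en-1-one
Conditions: DMF-DMA (1.2 equiv), toluene, 80 °C, 2–3 h
Reagents that add atoms: DMF-DMA, COC(OC)N(C)C
Why: Enaminone condensation of the methyl ketone; only a slight excess and moderate temperature are used so that the free 4-OH is not O-methylated, and the E-enaminone forms as the thermodynamic isomer.

**Step 8 (key step)**
Reactants: 8; 12 (3 equiv)
Product: 13, 7-hydroxy-3-[2-methoxy-3-(3-methylbut-2-en-1-yl)-4,6-bis(triisopropylsilyloxy)phenyl]-4H-chromen-4-one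
Conditions: fac-Ir(ppy)3 (2 mol %), 2,6-lutidine (1.5 equiv), degassed DMSO, 455 nm LEDs, rt, Ar
Reagents that add atoms: none
Why: Proposed new method: excited fac-Ir(ppy)3 transfers an electron to the aryl iodide, which fragments to the aryl σ-radical; this adds to the electron-rich α-carbon of the enaminone to give an α-amino radical, Ir(IV) oxidises that radical to the iminium (closing a redox-neutral cycle), and the chelated 2-OH attacks the iminium and Me2NH is lost to give the 3-arylchromone. The closest known reactions are the photoredox Meerwein-type arylation/annulation of o-hydroxyaryl enaminones with aryldiazonium salts and the photoredox reduction of unactivated aryl iodides to aryl radicals.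

**Step 9**
Reactants: 13
Product: 14, glicoricone, 3-[4,6-dihydroxy-2-methoxy-3-(3-methylbut-2-en-1-yl)phenyl]-7-hydroxy-4H-chromen-4-one
Conditions: TBAF (2.5 equiv), AcOH (2.5 equiv), THF, 0 °C → rt
Reagents that add atoms: none
Why: Fluoride cleavage of the two aryl silyl ethers; acetic acid buffering keeps the electron-rich polyphenol from oxidising, and the prenyl group and chromone are untouched.

## Compound list
1 | resorcinol | Oc1cccc(O)c1 | starting material
2 | 1,3-bis(triisopropylsilyloxy)benzene | CC(C)[Si](Oc1cccc(O[Si](C(C)C)(C(C)C)C(C)C)c1)(C(C)C)C(C)C | intermediate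
3 | 3,5-bis(triisopropylsilyloxy)phenol | Oc1cc(O[Si](C(C)C)(C(C)C)C(C)C)cc(O[Si](C(C)C)(C(C)C)C(C)C)c1 | intermediate
4 | iodomethane | CI | starting material
5 | 1-methoxy-3,5-bis(triisopropylsilyloxy)benzene | COc1cc(O[Si](C(C)C)(C(C)C)C(C)C)cc(O[Si](C(C)C)(C(C)C)C(C)C)c1 | intermediate
6 | prenyl bromide | CC(C)=CCBr | starting material
7 | 1-methoxy-2-(3-methylbut-2-en-1-yl)-3,5-bis(triisopropylsilyloxy)benzene | COc1cc(O[Si](C(C)C)(C(C)C)C(C)C)cc(O[Si](C(C)C)(C(C)C)C(C)C)c1CC=C(C)C | intermediate
8 | 1-iodo-2-methoxy-3-(3-methylbut-2-en-1-yl)-4,6-bis(triisopropylsilyloxy)benzene | COc1c(I)c(O[Si](C(C)C)(C(C)C)C(C)C)cc(O[Si](C(C)C)(C(C)C)C(C)C)c1CC=C(C)C | intermediate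
9 | acetic acid | CC(=O)O | starting material
10 | 1-(2,4-dihydroxyphenyl)ethan-1-one | CC(=O)c1ccc(O)cc1O | intermediate
11 | N,N-dimethylformamide dimethyl acetal | COC(OC)N(C)C | starting material
12 | (E)-1-(2,4-dihydroxyphenyl)-3-(dimethylamino)prop-2-en-1-one | CN(C)/C=C/C(=O)c1ccc(O)cc1O | intermediate
13 | 7-hydroxy-3-[2-methoxy-3-prenyl-4,6-bis(triisopropylsilyloxy)phenyl]-4H-chromen-4-one | COc1c(CC=C(C)C)c(O[Si](C(C)C)(C(C)C)C(C)C)cc(O[Si](C(C)C)(C(C)C)C(C)C)c1-c1coc2cc(O)ccc2c1=O | intermediate
14 | glicoricone | COc1c(CC=C(C)C)c(O)cc(O)c1-c1coc2cc(O)ccc2c1=O | target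

## Totals
Total steps: 9. Longest linear sequence: 7 (Steps 1–5, 8, 9).

## Three steps most likely to fail
1. **Step 8.** The electron-rich, doubly ortho-substituted iodide may accept an electron slowly. The aryl radical may also be quenched by 1,5-H transfer from an ortho OTIPS isopropyl group or by the free phenols of 12. Fallback: form the same bond by a photostimulated SRN1 radical-chain α-arylation of the potassium enolate of ketone 10 with 8 (KOt-Bu, DMSO, hν), then close the pyranone on the resulting deoxybenzoin with DMF-DMA.
2. **Step 5.** The prenyl CH2 may be deprotonated instead of the ring, or lithiation next to OTIPS may be slow. Fallback: drop the sequential lithiations; di-iodinate 5 with NIS at both OMe-ortho positions, then do a single I/Mg exchange (i-PrMgCl·LiCl) and Cu-catalysed prenylation to reach 8 directly.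
3. **Step 4.** Ortho-lithiation flanked by a TIPS ether may be sluggish or give silyl migration. Fallback: C-prenylate phenol 3 ortho to its free OH as the sodium phenoxide in toluene (the para site is shielded by two OTIPS groups), then O-methylate to reach 7.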